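## The problem

The target is a diarylmethane in which two hexasubstituted benzene rings are joined by one CH2 group; it has no stereocentre, so every difficulty is one of regiochemistry on fully substituted phloroglucinol rings. Ring A carries three free hydroxyls that alternate with the methyl, butyryl and bridge carbons, whereas in ring B the oxygen para to the bridge carbon, between the methyl carbon and the butyryl carbon, is a methyl ether, so one oxygen out of three has to be singled out. The rings are therefore not two copies of one monomer, and joining two finished acylphloroglucinols through a one-carbon electrophile would be a cross-coupling of two nearly identical nucleophiles; the bridge is better made while only one aromatic ring exists. The electron-rich polyphenols oxidize in air under base, and the bridge, flanked by hydroxyls on both rings, can be cleaved or scrambled through quinone methides in hot alkali or through ipso-protonation in strong acid. The methyl ether next to a ketone is at risk with hard Lewis acids, and the two enolizable aryl ketones do not tolerate the strong bases of enolate chemistry. The enabling feature is the alternation in ring A: bridge-bearing carbon, hydroxyl carbon and acyl-bearing carbon are the γ-carbon, carbonyl carbon and α-carbon of a β-keto ester (a 1,3-dinucleophile), and hydroxyl carbon, methyl carbon and hydroxyl carbon are a methylmalonyl 1,3-dielectrophile. A second useful feature follows: once ring A is closed this way and its ester removed, each ring keeps exactly one unsubstituted carbon, and in both rings it is the carbon that bears butyryl in the target.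

## Retrosynthesis

**22 ⇒ 20 + 21 (two molecules).** Both aryl–acyl bonds are cut at once, so two molecules of butyric acid 21 are needed for one of pentaphenol 20. Pentaphenol 20 has a single free carbon on each ring, so the double C-acylation has no regiochemical choice. Cutting at the bridge instead would be shorter on paper but would ask two similar phloroglucinols to cross-couple. Keeping the ring B ketone from the start would expose an enolizable ketone to the amide base needed for diene 14. The forward step must acylate twice without acid cleavage of the bridge or of the methyl ether.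

**20 ⇒ 18.** A carboxyl group is put back on the free ring A carbon and three benzyl groups are added, giving benzyl ester 18 with ring B as its dibenzyl ether. One hydrogenolysis should remove all three benzyl groups, and the 2,4,6-trihydroxybenzoic acid 19 loses CO2 on warming. A benzyl ester is preferred to a methyl ester because the latter would need hot alkali on an air-sensitive polyphenolate. The ester is traceless; its only task is to decide which carbons of the three-carbon unit are nucleophilic.

**18 ⇒ 14 + 16.** Two ring A bonds are cut: bridge-bearing carbon to hydroxyl carbon, and ester-bearing carbon to hydroxyl carbon. This splits ring A into the 1-benzyloxy-1,3-bis(silyloxy)diene 14 and methylmalonyl dichloride 16. The cut brings the methyl group and the bridge in on separate components, so ring A is fully substituted as it forms and the bridge is never made by arene–arene coupling. The forward reaction must acylate the diene terminus first and then close through carbon, not through an enol oxygen.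

**14 ⇒ 13 ⇒ 12.** The diene is the twofold enol silyl ether of β-keto ester 12, reached through the mono silyl enol ether 13. This is a pure functional-group change. It is only safe because ring B of 12 carries ethers and one aryl C–H, and no carbonyl group.

**12 ⇒ 9 + 10.** The bond between the ketone carbon and the ester α-carbon is cut, leading to propanoic acid 9 and malonate half-ester salt 10. The neighbouring cut, alkylation of an acetoacetate dianion by a 2,4,6-trialkoxybenzyl halide, was set aside because such halides ionize and self-alkylate at the free ring carbon. The bridge carbon is therefore kept at the acid and aldehyde oxidation levels, and no strong base is needed.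

**9 ⇒ 5 + 6.** The bond between the future bridge carbon and its neighbour is cut as a C=C bond that is reduced in the same flask. Aldehyde 5 and Meldrum's acid 6 give the two-carbon extension in one operation.

**5 ⇒ 4 ⇒ 3 ⇒ 1.** The benzyl ethers, the methyl ether and the formyl group are removed in turn. The aldehyde of 3 sits between two hydroxyls and para to the third, so the oxygen that must become the methyl ether is the one oxygen that differs from the other two. The two free positions of 1 are equivalent, so the formylation has no regiochemical issue.

**16 ⇒ 15.** The dichloride is made from methylmalonic acid 15 in one step.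

## Roads not taken

Alternative 1: The cut removes the ring A butyryl group together with the oxygen on the neighbouring carbon. CsF-induced elimination from silyl triflate A2 would give aryne A3. Butyric acid 21 adds through oxygen at the aryne carbon beside the methyl carbon, and the aryl anion takes the acyl group by O-to-C shift, giving A1. Hydrogenolysis then leads to 22.
- Merits: ketone and ortho-hydroxyl arrive together under mild, non-acidic conditions, and the benzyloxy group next to the aryne plausibly directs the oxygen nucleophile to the distal carbon.
- Weak points: A2 is a hexasubstituted benzene that already contains the whole of ring A, the bridge and ring B, so the key step adds no skeleton and the precursor is long to make. The aryl anion must shift an acyl group through a four-membered transition state in competition with protonation by the acid. The aryne is hindered on both sides.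
- Comparison: its endgame is kinder to the bridge than step 11 of the chosen plan, and that is a real advantage. The chosen plan sets against it a key step that builds ring A from two small pieces and a far shorter access to its substrate.

Alternative 2: The cut takes ring B apart into cyclobutenone A5 and 1-methoxypropyne A6. On heating, electrocyclic opening, [2+2] addition, a second opening and a 6π closure would give phenol A4.
- Merits: the polarity of the ynol ether fixes methyl between hydroxyl and methoxy and places methoxy next to the unsubstituted carbon, so ring B regiochemistry is unambiguous. This is better than step 2 of the chosen plan, which relies on differentiating three hydroxyls. The two remaining ring B oxygens also emerge differentiated.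
- Weak points: ring A has to be made complete, tribenzylated and butyrylated beforehand and then attached to the sp3 carbon of A5. That is the less accessible regioisomer of a siloxycyclobutenone. A6 is volatile and sensitive. A4 still lacks the ring B butyryl group, so a late acylation next to a methyl ether remains.
- Comparison: the chosen plan accepts a less certain ether placement, backed by a chelation-controlled fallback. In return it avoids strained and sensitive reagents and builds both rings from cheap phloroglucinol-level materials.

Alternative 3: Only one ring A bond is cut, between the butyryl-bearing carbon and the hydroxyl carbon next to the bridge-bearing carbon. Mg(OMe)2 would fold triketo ester A8 by Claisen attack of its C6 methylene on the ester, giving A7. Hydrogenolysis would then give 22.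
- Merits: the butyryl group comes with the chain, so there is no traceless ester and no late acylation. The sequence after ring closure is two steps shorter and never exposes the bridged polyphenol to a Lewis acid. In this respect it is better than the chosen plan.
- Weak points: A8 is a branched tetracarbonyl chain with two carbon substituents. Its assembly needs successive acylations of polyanions in the presence of the enolizable ring B ketone. It can also fold by aldol closure onto the C7 ketone or lactonize to a pyranone, and the two substituents work against the planar chelated enolate that favours the Claisen mode.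
- Comparison: the chosen plan has the same carbon-versus-oxygen question. Its open-chain intermediate has only one carbocyclic mode, and its precursor is a single β-keto ester made without strong base in the presence of any ketone. The price is the two-step endgame.

Key step: step 9

Assumption: the enol ether double bonds of 13, 14 and 17 are drawn with one geometry for definiteness; mixtures are expected and are of no consequence because these carbons become aromatic, and for the same reason 17 and F2 are mixtures of diastereomers.

## Route

Step 1
Reactants: 1 2,4,6-trihydroxytoluene (2-methylbenzene-1,3,5-triol)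
Product: 3 2,4,6-trihydroxy-3-methylbenzaldehyde, via aryl iminium chloride 2 (not isolated)
Conditions: POCl3 (1.1 equiv), DMF, EtOAc, 0 °C → rt; then H2O, 60 °C
Reagents that add atoms: N,N-dimethylformamide CN(C)C=O; water O
Why: Vilsmeier–Haack formylation; the two free ring positions of 1 are equivalent and the iminium group of 2 deactivates the ring against a second attack, so a single aldehyde should result.

Step 2
Reactants: 3 2,4,6-trihydroxy-3-methylbenzaldehyde
Product: 4 2,6-dihydroxy-4-methoxy-3-methylbenzaldehyde
Conditions: Me2SO4 (1.0 equiv), K2CO3 (1.0 equiv), acetone, rt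
Reagents that add atoms: dimethyl sulfate COS(=O)(=O)OC
Why: Williamson etherification with limiting base and electrophile; the hydroxyl para to the aldehyde is the most acidic and the only one that cannot hydrogen-bond to the carbonyl oxygen, so it should react first.

Step 3
Reactants: 4 2,6-dihydroxy-4-methoxy-3-methylbenzaldehyde
Product: 5 2,6-bis(benzyloxy)-4-methoxy-3-methylbenzaldehyde
Conditions: BnBr (2.4 equiv), K2CO3, DMF, 60 °C
Reagents that add atoms: benzyl bromide BrCc1ccccc1 (two equivalents are incorporated)
Why: Williamson etherification; excess halide in a dipolar solvent with heating should overcome the hydrogen bonding of both ortho hydroxyls, and benzyl is chosen because all benzyl groups leave together in step 10.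

Step 4
Reactants: 5 2,6-bis(benzyloxy)-4-methoxy-3-methylbenzaldehyde; 6 Meldrum's acid (2,2-dimethyl-1,3-dioxane-4,6-dione)
Product: 9 3-[2,6-bis(benzyloxy)-4-methoxy-3-methylphenyl]propanoic acid, via arylidene Meldrum's acid 7 (not isolated), via arylmethyl Meldrum's acid 8 (not isolated)
Conditions: HCO2H–Et3N (5:2), rt → 95 °C
Reagents that add atoms: none
Why: Reductive Knoevenagel sequence: condensation to 7, conjugate hydride transfer from formate to 8, then hydrolytic ring opening and decarboxylation at 95 °C; no benzylic halide and no strong base are involved, and benzyl ethers are inert to formate without a metal.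

Step 5
Reactants: 9 3-[2,6-bis(benzyloxy)-4-methoxy-3-methylphenyl]propanoic acid; 10 potassium benzyl malonate
Product: 12 benzyl 5-[2,6-bis(benzyloxy)-4-methoxy-3-methylphenyl]-3-oxopentanoate, via acyl imidazolide 11 (not isolated)
Conditions: CDI, THF, rt; then 10, MgCl2, Et3N, THF–MeCN, rt → 45 °C; aq. HCl work-up
Reagents that add atoms: none
Why: Masamune–Brooks homologation: the enolate generated from 10 with MgCl2 and Et3N is C-acylated by the imidazolide, and the adduct decarboxylates to the β-keto ester under near-neutral conditions.

Step 6
Reactants: 12 benzyl 5-[2,6-bis(benzyloxy)-4-methoxy-3-methylphenyl]-3-oxopentanoate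
Product: 13 benzyl (2Z)-5-[2,6-bis(benzyloxy)-4-methoxy-3-methylphenyl]-3-(trimethylsilyloxy)pent-2-enoate
Conditions: Me3SiCl (1.5 equiv), Et3N (1.6 equiv), toluene, rt
Reagents that add atoms: chlorotrimethylsilane C[Si](C)(C)Cl
Why: O-silylation of the enol of a β-keto ester by amine and chlorosilane, the standard first stage of 1,3-bis(silyloxy)diene preparation.

Step 7
Reactants: 13 benzyl (2Z)-5-[2,6-bis(benzyloxy)-4-methoxy-3-methylphenyl]-3-(trimethylsilyloxy)pent-2-enoate
Product: 14 (1Z,3Z)-1-(benzyloxy)-5-[2,6-bis(benzyloxy)-4-methoxy-3-methylphenyl]-1,3-bis(trimethylsilyloxy)penta-1,3-diene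
Conditions: LiN(iPr)2 (1.2 equiv), THF, −78 °C; then Me3SiCl, −78 °C → rt
Reagents that add atoms: chlorotrimethylsilane C[Si](C)(C)Cl
Why: Kinetic γ-deprotonation of the silyl enol ether and O-silylation of the dienolate, the standard second stage of 1-alkoxy-1,3-bis(silyloxy)diene preparation; ring B offers the amide base no carbonyl group and no acidic C–H because its butyryl group is introduced only in step 11.

Step 8
Reactants: 15 methylmalonic acid
Product: 16 methylmalonyl dichloride
Conditions: SOCl2 (excess), 50 °C; distillation
Reagents that add atoms: thionyl chloride O=S(Cl)Cl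
Why: Standard conversion of a malonic acid into its dichloride; no base is present, so no ketene is formed from the acidic α-hydrogen.

Step 9
Reactants: 14 (1Z,3Z)-1-(benzyloxy)-5-[2,6-bis(benzyloxy)-4-methoxy-3-methylphenyl]-1,3-bis(trimethylsilyloxy)penta-1,3-diene; 16 methylmalonyl dichloride
Product: 18 benzyl 3-{[2,6-bis(benzyloxy)-4-methoxy-3-methylphenyl]methyl}-2,4,6-trihydroxy-5-methylbenzoate, via C4-acylated acid chloride 17 (not isolated)
Conditions: 16 (1.05 equiv), CH2Cl2, −78 °C → rt; aq. HCl work-up
Reagents that add atoms: none
Why: The diene terminus C4, the most nucleophilic carbon of this vinylogous silyl ketene acetal, attacks one acid chloride of 16 with loss of Me3SiCl and gives 17, in which C2 is still a silyl enol ether and the second acid chloride sits five bonds away. C2 then attacks that acyl carbon in a 6-exo-trig closure with loss of the second Me3SiCl, and the resulting 2,4,6-trioxocyclohexanecarboxylate tautomerizes to the benzene-1,3,5-triol 18, which makes the sequence irreversible. The closest known reaction types are the terminal C-acylation of 1-alkoxy-1,3-bis(silyloxy)dienes by acid chlorides to 3,5-dioxo esters, their [3+3] cyclizations with 1,3-dielectrophiles to salicylates, and the Effenberger annulation of silyl enol ethers with malonyl dichloride. No stereocentre is created, and the two sp3 centres of 17 disappear on aromatization. Three selectivities are needed: C4 before C2, which is inherent to the diene; carbon rather than enol oxygen in the ring closure, favoured because both oxygens of the dinucleophile start silylated and only the C-closed product can aromatize; and no acylation of the free ring B carbon, secured by adding no Lewis acid so that an aryl ether ring cannot compete with a silyl ketene acetal. Ring B is a bystander because it carries only ethers and one aryl C–H at this stage.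

Step 10
Reactants: 18 benzyl 3-{[2,6-bis(benzyloxy)-4-methoxy-3-methylphenyl]methyl}-2,4,6-trihydroxy-5-methylbenzoate
Product: 20 2-[(2,6-dihydroxy-4-methoxy-3-methylphenyl)methyl]-4-methylbenzene-1,3,5-triol, via trihydroxybenzoic acid 19 (not isolated)
Conditions: H2 (1 atm), 10% Pd/C, EtOAc–MeOH, rt; filter; then dioxane–H2O, 80 °C, Ar
Reagents that add atoms: none
Why: Hydrogenolysis of two benzyl ethers and the benzyl ester in one operation, then thermal protodecarboxylation, which 2,4,6-trihydroxybenzoic acids undergo readily through ipso-protonation; neutral conditions spare the bridge, and the air-sensitive product is carried on directly.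

Step 11
Reactants: 20 2-[(2,6-dihydroxy-4-methoxy-3-methylphenyl)methyl]-4-methylbenzene-1,3,5-triol; 21 butyric acid
Product: 22 1-[3-{[3-butanoyl-2,6-dihydroxy-4-methoxy-5-methylphenyl]methyl}-2,4,6-trihydroxy-5-methylphenyl]butan-1-one (target)
Conditions: 21 (excess, as solvent), BF3·OEt2, 70 °C; ice–water work-up
Reagents that add atoms: butyric acid CCCC(=O)O (the second of the two equivalents of 21 that are incorporated, one per ring)
Why: Twofold Friedel–Crafts C-acylation of phenols by a carboxylic acid activated with BF3, which consumes two molecules of 21 and releases two of water; each ring has one free carbon and each acyl group deactivates its ring against further reaction. BF3 is preferred to AlCl3 because it should leave the methyl ether beside the new ring B ketone intact.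

## Compound list

1 | 2,4,6-trihydroxytoluene | Cc1c(O)cc(O)cc1O | starting material
2 | N,N-dimethyl-1-(2,4,6-trihydroxy-3-methylphenyl)methaniminium chloride | C[N+](C)=Cc1c(O)cc(O)c(C)c1O.[Cl-] | intermediate
3 | 2,4,6-trihydroxy-3-methylbenzaldehyde | O=Cc1c(O)cc(O)c(C)c1O | intermediate
4 | 2,6-dihydroxy-4-methoxy-3-methylbenzaldehyde | O=Cc1c(O)cc(OC)c(C)c1O | intermediate
5 | 2,6-bis(benzyloxy)-4-methoxy-3-methylbenzaldehyde | O=Cc1c(OCc2ccccc2)cc(OC)c(C)c1OCc1ccccc1 | intermediate
6 | Meldrum's acid (2,2-dimethyl-1,3-dioxane-4,6-dione) | CC1(C)OC(=O)CC(=O)O1 | starting material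
7 | 5-{[2,6-bis(benzyloxy)-4-methoxy-3-methylphenyl]methylidene}-2,2-dimethyl-1,3-dioxane-4,6-dione | CC1(C)OC(=O)C(=Cc2c(OCc3ccccc3)cc(OC)c(C)c2OCc2ccccc2)C(=O)O1 | intermediate
8 | 5-{[2,6-bis(benzyloxy)-4-methoxy-3-methylphenyl]methyl}-2,2-dimethyl-1,3-dioxane-4,6-dione | CC1(C)OC(=O)C(Cc2c(OCc3ccccc3)cc(OC)c(C)c2OCc2ccccc2)C(=O)O1 | intermediate
9 | 3-[2,6-bis(benzyloxy)-4-methoxy-3-methylphenyl]propanoic acid | OC(=O)CCc1c(OCc2ccccc2)cc(OC)c(C)c1OCc1ccccc1 | intermediate
10 | potassium benzyl malonate (potassium 3-(benzyloxy)-3-oxopropanoate) | [K+].[O-]C(=O)CC(=O)OCc1ccccc1 | starting material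
11 | 3-[2,6-bis(benzyloxy)-4-methoxy-3-methylphenyl]-1-(1H-imidazol-1-yl)propan-1-one | O=C(CCc1c(OCc2ccccc2)cc(OC)c(C)c1OCc1ccccc1)n1ccnc1 | intermediate
12 | benzyl 5-[2,6-bis(benzyloxy)-4-methoxy-3-methylphenyl]-3-oxopentanoate | O=C(CCc1c(OCc2ccccc2)cc(OC)c(C)c1OCc1ccccc1)CC(=O)OCc1ccccc1 | intermediate
13 | benzyl (2Z)-5-[2,6-bis(benzyloxy)-4-methoxy-3-methylphenyl]-3-(trimethylsilyloxy)pent-2-enoate | C[Si](C)(C)O/C(CCc1c(OCc2ccccc2)cc(OC)c(C)c1OCc1ccccc1)=C\C(=O)OCc1ccccc1 | intermediate
14 | (1Z,3Z)-1-(benzyloxy)-5-[2,6-bis(benzyloxy)-4-methoxy-3-methylphenyl]-1,3-bis(trimethylsilyloxy)penta-1,3-diene | c1ccccc1CO/C(O[Si](C)(C)C)=C/C(O[Si](C)(C)C)=C/Cc1c(OCc2ccccc2)cc(OC)c(C)c1OCc1ccccc1 | intermediate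
15 | methylmalonic acid | CC(C(=O)O)C(=O)O | starting material
16 | methylmalonyl dichloride | CC(C(=O)Cl)C(=O)Cl | intermediate
17 | benzyl (2Z)-4-{[2,6-bis(benzyloxy)-4-methoxy-3-methylphenyl]methyl}-7-chloro-6-methyl-5,7-dioxo-3-(trimethylsilyloxy)hept-2-enoate (diastereomer mixture) | O=C(OCc1ccccc1)/C=C(\O[Si](C)(C)C)C(Cc1c(OCc2ccccc2)cc(OC)c(C)c1OCc1ccccc1)C(=O)C(C)C(=O)Cl | intermediate
18 | benzyl 3-{[2,6-bis(benzyloxy)-4-methoxy-3-methylphenyl]methyl}-2,4,6-trihydroxy-5-methylbenzoate | O=C(OCc1ccccc1)c1c(O)c(C)c(O)c(Cc2c(OCc3ccccc3)cc(OC)c(C)c2OCc2ccccc2)c1O | intermediate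
19 | 3-[(2,6-dihydroxy-4-methoxy-3-methylphenyl)methyl]-2,4,6-trihydroxy-5-methylbenzoic acid | OC(=O)c1c(O)c(C)c(O)c(Cc2c(O)cc(OC)c(C)c2O)c1O | intermediate
20 | 2-[(2,6-dihydroxy-4-methoxy-3-methylphenyl)methyl]-4-methylbenzene-1,3,5-triol | Cc1c(O)cc(O)c(Cc2c(O)cc(OC)c(C)c2O)c1O | intermediate
21 | butyric acid | CCCC(=O)O | starting material
22 | 1-[3-{[3-butanoyl-2,6-dihydroxy-4-methoxy-5-methylphenyl]methyl}-2,4,6-trihydroxy-5-methylphenyl]butan-1-one | CCCC(=O)c1c(O)c(C)c(O)c(Cc2c(O)c(C)c(OC)c(C(=O)CCC)c2O)c1O | target

## Step count and weak points

Total step count: 11. Longest linear sequence: 10 steps (steps 1–7 and 9–11); step 8 is a one-step side branch.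

**Step 9 (key step).** The most likely failure is closure of the second bond through oxygen. After the first acylation, C4–H of 17 lies between two carbonyl groups and enolizes easily in the Me3SiCl/HCl medium. The oxygen on C3 is then as well placed for the remaining acid chloride as C2 is. Intermolecular acylation of a second diene molecule is the other leak. Fallback: setting out from 14 and 16, the O-closed isomer is accepted and isolated as benzyl 2-(3-{[2,6-bis(benzyloxy)-4-methoxy-3-methylphenyl]methyl}-4-hydroxy-5-methyl-6-oxo-6H-pyran-2-yl)acetate F1. Treatment with NaOCH2Ph in benzyl alcohol–THF at 60 °C should open the lactone to dibenzyl 4-{[2,6-bis(benzyloxy)-4-methoxy-3-methylphenyl]methyl}-2-methyl-3,5-dioxoheptanedioate F2, which is not isolated. F2 closes by Claisen condensation of its C6 methylene on the C1 ester. Only this mode can aromatize, so the equilibria should drain into 18, where the route is rejoined. Benzyloxide is used so that ester exchange cannot alter the benzyl ester.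

**Step 11.** The risk is acid-induced scission and scrambling of the methylene bridge before both rings are deactivated by acylation. Ipso-protonation of the very electron-rich ring A at the bridge carbon would release a stabilized hydroxybenzyl cation. Incomplete acylation of the less nucleophilic ring B, which would stop the reaction after the first of the two butyryl transfers, is a second risk. Fallback: setting out from 20, a twofold Houben–Hoesch reaction with butyronitrile, ZnCl2 and HCl in Et2O at 0 °C should precipitate 1-[3-{[3-(1-iminiobutyl)-2,6-dihydroxy-4-methoxy-5-methylphenyl]methyl}-2,4,6-trihydroxy-5-methylphenyl]butan-1-iminium dichloride F3. The C–C bonds are then formed cold, and both rings are deactivated as iminium salts before any heating. Hydrolysis in warm water returns the route to 22.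

**Step 2.** The risk is insufficient discrimination between the para hydroxyl and whichever ortho hydroxyl is not hydrogen-bonded at a given moment, which leads to over-alkylation. Fallback: setting out from 3, exhaustive methylation (excess Me2SO4, K2CO3, acetone, reflux) gives 2,4,6-trimethoxy-3-methylbenzaldehyde F4. AlCl3 in CH2Cl2 then cleaves the two methyl ethers ortho to the aldehyde through six-membered chelates. The para ether cannot chelate and stays, and the route is rejoined at 4.

**Step 4.** The risk is slow hydride transfer from formate to a push–pull, doubly ortho-substituted arylidene, and benzyl loss or migration in hot formic acid. Fallback: setting out from 5, Knoevenagel–Doebner condensation with malonic acid (pyridine, piperidine, 90 °C) gives (2E)-3-[2,6-bis(benzyloxy)-4-methoxy-3-methylphenyl]prop-2-enoic acid F5. Homogeneous hydrogenation (H2, RhCl(PPh3)3, benzene–EtOH) saturates the alkene without touching the benzyl ethers and rejoins the route at 9.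

## Further compounds

F1 | step 9 | benzyl 2-(3-{[2,6-bis(benzyloxy)-4-methoxy-3-methylphenyl]methyl}-4-hydroxy-5-methyl-6-oxo-6H-pyran-2-yl)acetate | O=C(Cc1oc(=O)c(C)c(O)c1Cc1c(OCc2ccccc2)cc(OC)c(C)c1OCc1ccccc1)OCc1ccccc1
F2 | step 9 | dibenzyl 4-{[2,6-bis(benzyloxy)-4-methoxy-3-methylphenyl]methyl}-2-methyl-3,5-dioxoheptanedioate (diastereomer mixture) | O=C(OCc1ccccc1)C(C)C(=O)C(Cc1c(OCc2ccccc2)cc(OC)c(C)c1OCc1ccccc1)C(=O)CC(=O)OCc1ccccc1
F3 | step 11 | 1-[3-{[3-(1-iminiobutyl)-2,6-dihydroxy-4-methoxy-5-methylphenyl]methyl}-2,4,6-trihydroxy-5-methylphenyl]butan-1-iminium dichloride | CCCC(=[NH2+])c1c(O)c(C)c(O)c(Cc2c(O)c(C)c(OC)c(C(=[NH2+])CCC)c2O)c1O.[Cl-].[Cl-]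
F4 | step 2 | 2,4,6-trimethoxy-3-methylbenzaldehyde | O=Cc1c(OC)cc(OC)c(C)c1OC
F5 | step 4 | (2E)-3-[2,6-bis(benzyloxy)-4-methoxy-3-methylphenyl]prop-2-enoic acid | OC(=O)/C=C/c1c(OCc2ccccc2)cc(OC)c(C)c1OCc1ccccc1
A1 | alternative 1 | 1-[2,4-bis(benzyloxy)-3-{[2,6-bis(benzyloxy)-3-butanoyl-4-methoxy-5-methylphenyl]methyl}-6-hydroxy-5-methylphenyl]butan-1-one | CCCC(=O)c1c(O)c(C)c(OCc2ccccc2)c(Cc2c(OCc3ccccc3)c(C)c(OC)c(C(=O)CCC)c2OCc2ccccc2)c1OCc1ccccc1
A2 | alternative 1 | 3,5-bis(benzyloxy)-4-{[2,6-bis(benzyloxy)-3-butanoyl-4-methoxy-5-methylphenyl]methyl}-2-methyl-6-(trimethylsilyl)phenyl trifluoromethanesulfonate | C[Si](C)(C)c1c(OS(=O)(=O)C(F)(F)F)c(C)c(OCc2ccccc2)c(Cc2c(OCc3ccccc3)c(C)c(OC)c(C(=O)CCC)c2OCc2ccccc2)c1OCc1ccccc1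
A3 | alternative 1 | 3,5-bis(benzyloxy)-4-{[2,6-bis(benzyloxy)-3-butanoyl-4-methoxy-5-methylphenyl]methyl}-6-methyl-1,2-didehydrobenzene | CC1=C(OCc2ccccc2)C(Cc2c(OCc3ccccc3)c(C)c(OC)c(C(=O)CCC)c2OCc2ccccc2)=C(OCc2ccccc2)C#C1
A4 | alternative 2 | 1-[2,4,6-tris(benzyloxy)-3-{[2-hydroxy-4-methoxy-3-methyl-6-(triisopropylsilyloxy)phenyl]methyl}-5-methylphenyl]butan-1-one | CCCC(=O)c1c(OCc2ccccc2)c(C)c(OCc2ccccc2)c(Cc2c(O)c(C)c(OC)cc2O[Si](C(C)C)(C(C)C)C(C)C)c1OCc1ccccc1
A5 | alternative 2 | 4-{[2,4,6-tris(benzyloxy)-3-butanoyl-5-methylphenyl]methyl}-3-(triisopropylsilyloxy)cyclobut-2-en-1-one (racemic) | CCCC(=O)c1c(OCc2ccccc2)c(C)c(OCc2ccccc2)c(CC2C(=O)C=C2O[Si](C(C)C)(C(C)C)C(C)C)c1OCc1ccccc1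
A6 | alternative 2 | 1-methoxyprop-1-yne | CC#COC
A7 | alternative 3 | 1-[3-{[2,6-bis(benzyloxy)-3-butanoyl-4-methoxy-5-methylphenyl]methyl}-2,4,6-trihydroxy-5-methylphenyl]butan-1-one | CCCC(=O)c1c(O)c(C)c(O)c(Cc2c(OCc3ccccc3)c(C)c(OC)c(C(=O)CCC)c2OCc2ccccc2)c1O
A8 | alternative 3 | methyl 2-{[2,6-bis(benzyloxy)-3-butanoyl-4-methoxy-5-methylphenyl]methyl}-4-methyl-3,5,7-trioxodecanoate (diastereomer mixture) | COC(=O)C(Cc1c(OCc2ccccc2)c(C)c(OC)c(C(=O)CCC)c1OCc1ccccc1)C(=O)C(C)C(=O)CC(=O)CCC
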